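## Structural features

The target is a C20 diterpenoid monoacetate on a trans-fused hydroazulene. A seven-membered ring (C1, C10, C9, C8, C7, C6, C5) shares the C1–C5 bond with a cyclopentene (C1 to C5) that has its alkene at C2=C3 and a methyl group on C4. C10 is an sp2 carbon carrying an exocyclic methylene; it lies between the allylic C9 carbinol (α face) and the ring-fusion C1–H, which is allylic to both ring alkenes. C6 carries a β hydroxyl and C7 a β side chain: C11 (methyl), C12 (acetate), C13 (methylene), C14 (free allylic hydroxyl), C15 (isopropenyl). Of the nine stereocentres, C4, C5 and C1 form a contiguous all-trans triad that continues without a gap through C6, C7, C11 and C12; C9 and C14 stand apart. The fragile points are the C12 acetate (1,3 to the free C14 hydroxyl and 1,4 to the C6 hydroxyl, so it migrates under base), the two ionisable allylic alcohols, three alkenes, and C1–H, which becomes epimerisable whenever C10 is a carbonyl. The real difficulty is not ring size. It is control over seven contiguous centres spanning ring and chain, one acylated oxygen among four, and the C9 hydroxyl / C10 methylene pair next to C1. The key step uses the fact that C10 is stereochemically silent in the target yet bonded to C1: a silyloxy group on C10 of a cycloheptenone (C6 carbonyl, C5=C1 alkene) can steer C1, C5 and, with a catalyst, C4, and is then erased by oxidation and methylenation.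

## Logic of the disconnections

**33 back to 32 and 31.** The bonds cut are the O–Si bonds at O6 and O9 and the C14–H bond. The acetate must sit on O12 while O14 is free, so C14 is kept as a ketone until O12 is acylated and the two oxygens never compete. This avoids any selective acylation and any protecting group on O14. The reduction of 31 must be reagent-controlled, and the desilylation of 32 must be non-basic so that the acetate does not move.

**31 back to 30, then to 27 and 29.** The bonds cut are the acyl–O12 bond and C12–C13. A carbinol β to a carbonyl is an aldol retron, and the C11 stereocentre of 27 can direct the addition. The last four chain carbons then come from a five-carbon enone derivative. The addition to 27 must follow the Felkin–Anh sense and must not epimerise C11.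

**27 back to 26, 25 and 23.** In the backward sense the O6–C12 bond is re-formed: the C12 aldehyde and the O6 hydroxyl are folded into a cyclic acetal. In 23 the O6 oxygen is protected and C12 is masked by the same atoms. The forward steps must open the acetal mildly and must tell a primary from a secondary silyl ether.

**23 back to 22, 21, 19, 18 and 17.** The bonds cut are C10=CH2 (back to a ketone), C9–O (back to an enolate) and the C10 carbonyl (back to the silyl-protected carbinol). The ketone is what makes C9 oxygenation possible, and it derives from the oxygen that earlier served as the control element. This removes the C9 stereocentre and returns the sacrificial centre. Enolisation must go toward C9 and not toward C1, and oxygen must arrive on the α face.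

**17 back to 16, then to 14 and 15.** The bond cut is C7–C11. Delivery of C11 from a tether on O6 makes the cis relationship of O6 and the side chain a matter of geometry. The branch is removed and a simple cycloheptenol remains. The forward step needs a 5-exo closure of a secondary radical with the methyl group on the convex face.

**14 back to 13 and 11.** The C6 carbinol goes back to a carbonyl and the C7=C8 alkene to a saturated bond. What remains is a plain bicyclic ketone. Enolisation must be regioselective toward C7 and hydride must come from the α face.

**11 back to 10.** The bond cut is C2=C3. The bicycle becomes a cycloheptanone with two alkene arms. The arms must be trans on C1 and C5 and C4 must already be set.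

**10 back to 4, 8 and 7.** The bonds cut are C1–C2 and C4–C5. Both arms and three stereocentres (C1, C5, C4) then come from one enone, one vinyl nucleophile and one crotyl electrophile. The forward step must add anti to the C10 silyloxy group, trap the enolate regiospecifically at C5, and allylate at the substituted terminus with catalyst control at C4.

**4 back to 3, 2 and 1; 7 back to 5 and 6; 29 back to 28.** The O–Si bond, the carbonyl/carbinol pair (back to a meso peroxide) and the two C–O bonds of the peroxide are cut; 7 is split at its O–acyl bond and 29 at its O–Si bond. This reaches commercial materials in three steps for 4 and one step each for 7 and 29. The rearrangement of 2 must be enantioselective.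

## Other disconnections considered

**Alternative 1:** The cut is C7–C11, made through a temporary O6–C12 acetal link. In the forward step the bromoacetal A2 (C6 allylic alcohol derivative with the C7=C8 alkene, the C9 silyl ether and the C10 methylene already present) is treated with Bu3SnH and AIBN; the C11 radical closes 5-exo on C7 and should give the cis-fused ethyl acetal A1.
- In its favour: the tether fixes the C6/C7 relationship, the neutral radical conditions tolerate silyl ethers and alkenes, and the acetal is a latent C12 aldehyde.
- Against it as the organising step: it forms one skeletal bond and no ring of the target, it leaves the hydroazulene, the C4/C5/C1 triad and C9 to other chemistry, and A2 carries a doubly allylic C9 silyl ether that is more sensitive than anything the chosen plan exposes to the radical step. The C11 methyl orientation rests on a kinetic preference.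
- Comparison: on mechanism the two plans are equal, because the chosen route uses this same reaction in step 10 on the simpler substrate 16, and A1 is the same compound as 23. On structure the chosen key step does more (two bonds, three centres). For the side chain the alternative is the better tool, which is why it is kept as a subordinate step. Step economy is about equal, since only the order of operations differs.

**Alternative 2:** The cut is C1–C10, read backwards as contraction of the seven-membered ring to a cyclohexane. In the forward step BF3·OEt2 opens the oxirane of the trans-hydrindane epoxy alcohol A4 at C10 while the C9–C1 bond migrates, which should give the hydroazulen-9-one A3 with a hydroxymethyl group on C10.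
- In its favour: trans-hydrindanes are easier to build with stereocontrol than cycloheptanes, the shift is stereospecific (inversion at C10, retention at C1), and the allylic C1 migrates readily. The C9 carbonyl and the future methylene carbon arrive together, so on the C9/C10 problem this alternative is better than the chosen plan, which spends steps 11 to 15 on it. It also forms the seven-membered ring, whereas the chosen key step closes no ring.
- Against it: a Lewis acid meets two silyl ethers, a hydride shift or migration of C8 competes, A3 is a β-hydroxy ketone that can undergo retro-aldol cleavage or dehydrate early to a reactive α-methylene ketone, and the C9 ketone must later be reduced from the correct face. All of C4, C5, C1, C6, C7, C11 and the epoxide carbon must be set before the key step.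
- Comparison: a cationic rearrangement is less forgiving than the catalytic organometallic sequence, and the steps saved at C9/C10 are likely to be spent on making A4.

**Alternative 3:** The cuts are C8–C9 and C9–C10, with carbon monoxide as C9. In the forward step 9-BBN adds to the C7=C8 methylidene of the vinyl iodide A6, and Pd(PPh3)4 (zerovalent palladium) under CO then inserts carbon monoxide at C10 and couples the acyl group with the C8 borane, which should give the enone A5.
- In its favour: it is convergent and mild, it closes the seven-membered ring, and it places the C9 carbonyl beside the C10 methylene in one operation. On ring formation and on the C9/C10 pair it is better than the chosen plan.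
- Against it: the C7 stereocentre would arise from hydroboration of a 1,1-disubstituted alkene between two stereocentres under acyclic control; direct coupling without CO would give a six-membered ring; a seven-membered acylpalladium closure competes with oligomerisation; and A5 is an α-methylene ketone beside the doubly allylic C1–H, open to conjugate addition and alkene migration. The C4/C5/C1 triad must be made separately.
- Comparison: the chosen plan sets that triad in its first strategic step from a three-step precursor. The alternative is equal or better in convergence but carries an untested medium-ring carbonylation and an uncontrolled C7.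

Key step: step 5

Remark on the chemistry: atom numbers C1 to C15 are those of the target throughout; β is the ring face of H5 and α that of H1. The catalysts of steps 2 and 5 are written as the enantiomers assumed to give the configurations shown; should the sense of induction be the reverse, the pseudoenantiomeric alkaloid or the mirror-image ligand takes their place.

## Steps

Step 1
Reactants: 1 cyclohepta-1,3-diene
Product: 2 (1R,5S)-6,7-dioxabicyclo[3.2.2]non-8-ene (meso endoperoxide)
Conditions: O2, tetraphenylporphyrin (cat.), hν (visible), CH2Cl2, 0 °C
Reagents that add atoms: dioxygen, O=O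
Why: Singlet-oxygen [4+2] cycloaddition across the s-cis diene; suprafacial addition can only give the meso bicyclic peroxide, so no stereochemical choice arises.

Step 2
Reactants: 2 (1R,5S)-6,7-dioxabicyclo[3.2.2]non-8-ene
Product: 3 (R)-4-hydroxycyclohept-2-en-1-one
Conditions: 9-O-acetylcupreine (10 mol %), CH2Cl2, rt
Reagents that add atoms: none
Why: Enantioselective Kornblum–DeLaMare rearrangement: the chiral tertiary amine removes one of the two enantiotopic bridgehead protons with E2-type O–O cleavage, which desymmetrises the meso peroxide and sets the future C10 carbinol.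

Step 3
Reactants: 3 (R)-4-hydroxycyclohept-2-en-1-one
Product: 4 (R)-4-(tert-butyldimethylsilyloxy)cyclohept-2-en-1-one
Conditions: tBuMe2SiCl, imidazole, CH2Cl2, 0 °C to rt
Reagents that add atoms: tert-butyldimethylsilyl chloride, CC(C)(C)[Si](C)(C)Cl
Why: Standard silylation of a secondary alcohol; the mild base avoids β-elimination of the γ-oxygen and the stereocentre is untouched.

Step 4
Reactants: 5 (E)-but-2-en-1-ol; 6 methyl chloroformate
Product: 7 (E)-but-2-enyl methyl carbonate
Conditions: pyridine, CH2Cl2, 0 °C
Reagents that add atoms: none
Why: Acylation of a primary alcohol by a chloroformate; the E geometry, which the iridium step needs, is carried over unchanged.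

Step 5
Reactants: 4 (R)-4-(tert-butyldimethylsilyloxy)cyclohept-2-en-1-one; 8 vinylmagnesium bromide; 7 (E)-but-2-enyl methyl carbonate
Product: 10 (2R,3R,4R)-2-[(2S)-but-3-en-2-yl]-4-(tert-butyldimethylsilyloxy)-3-vinylcycloheptan-1-one, via bromomagnesium enolate 9 (not isolated)
Conditions: CuBr·SMe2 (10 mol %), CH2=CHMgBr, THF, −78 to −40 °C; then 7, [Ir(cod)Cl]2 (2 mol %), (Ra,R,R)-(1,1'-binaphthalene-2,2'-diyl) N,N-bis(1-phenylethyl)phosphoramidite (4 mol %, pre-activated with nPrNH2), THF, −40 °C to rt
Reagents that add atoms: none
Why: Transmetallation gives a vinylcopper species (monovalent copper) that adds to C1 of the enone and leaves a bromomagnesium enolate defined at C5–C6; the cyclometalated complex formed from [Ir(cod)Cl]2 (monovalent iridium) and the ligand ionises the carbonate with loss of CO2 to a trivalent iridium allyl complex, which the enolate attacks from outside at the methyl-bearing terminus. The closest known reaction types are the conjugate addition–enolate trapping used on 4-silyloxycycloalkenones and the iridium-catalysed branched allylic alkylation of ketone enolates. No ring is closed. C1 is set by the C10 silyloxy group, which blocks its own face so that the vinyl group enters anti; C5 is set by the new C1 vinyl group, the allyl electrophile approaching trans to it; C4 is set by the phosphoramidite ligand, which selects the face of the allyl fragment. The step needs regiochemical fidelity of the enolate, branched rather than linear allylation, and mono-allylation. The enolate position is secured because it is generated only by the conjugate addition, the branched outcome is the intrinsic preference of iridium allyl complexes, and the trans,trans arrangement is also the thermodynamic one at the epimerisable C5.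

Step 6
Reactants: 10 (2R,3R,4R)-2-[(2S)-but-3-en-2-yl]-4-(tert-butyldimethylsilyloxy)-3-vinylcycloheptan-1-one
Product: 11 trans-fused hydroazulenone: 10α-(tert-butyldimethylsilyloxy)-4β-methyl-1αH,5βH-bicyclo[5.3.0]dec-2-en-6-one (target numbering; 1R,4S,5R,10R)
Conditions: second-generation Grubbs catalyst (5 mol %), CH2Cl2, 40 °C
Reagents that add atoms: none
Why: Ring-closing metathesis of two monosubstituted alkenes held trans on adjacent ring carbons closes the cyclopentene with loss of ethene; no stereocentre is touched and the neutral conditions spare the epimerisable C5.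

Step 7
Reactants: 11 trans-fused hydroazulenone
Product: 13 dienone: 10α-(tert-butyldimethylsilyloxy)-4β-methyl-1αH,5βH-bicyclo[5.3.0]deca-2,7-dien-6-one (target numbering), via trimethylsilyl enol ether 12 (not isolated)
Conditions: LiN(iPr)2, Me3SiCl, THF, −78 °C; then Pd(OAc)2 (1.1 equiv), MeCN, rt
Reagents that add atoms: none
Why: Saegusa–Ito oxidation: the bulky amide removes a proton kinetically from the C7 methylene rather than from the tertiary C5, and palladation of the silyl enol ether by divalent palladium followed by β-hydride elimination gives the C7=C8 enone.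

Step 8
Reactants: 13 dienone
Product: 14 (6R)-allylic alcohol: 10α-(tert-butyldimethylsilyloxy)-4β-methyl-1αH,5βH-bicyclo[5.3.0]deca-2,7-dien-6β-ol (target numbering)
Conditions: NaBH4, CeCl3·7H2O, MeOH, −78 °C
Reagents that add atoms: none
Why: Luche 1,2-reduction; in the trans-fused system H5 is pseudo-axial, so the small hydride should enter C6 from the α face, anti-periplanar to that C–H bond, and leave the pseudo-equatorial β hydroxyl cis to H5.

Step 9
Reactants: 14 (6R)-allylic alcohol; 15 ethyl prop-1-enyl ether (E/Z mixture)
Product: 16 mixed bromoacetal: 6β-(2-bromo-1-ethoxypropoxy) derivative of 14 (mixture at the two new chain carbons)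
Conditions: N-bromosuccinimide, CH2Cl2, −40 to 0 °C
Reagents that add atoms: N-bromosuccinimide, O=C1CCC(=O)N1Br
Why: Bromoetherification: the enol ether is the most electron-rich alkene, takes up bromine at its β carbon, and the oxocarbenium ion is captured by the C6 hydroxyl; the new centres are either planarised or converged later.

Step 10
Reactants: 16 mixed bromoacetal
Product: 17 cis-fused tricyclic ethyl acetal: O6–C12 bridged 2-ethoxytetrahydrofuran with C7–C11 bond β, (11S)-methyl cis to H7, 10α-(tert-butyldimethylsilyloxy) (anomer mixture at C12)
Conditions: Bu3SnH (slow addition), AIBN (cat.), toluene, 80 °C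
Reagents that add atoms: none
Why: Ueno–Stork cyclisation: bromine abstraction gives the secondary C11 radical, which closes 5-exo-trig on C7; the O6 tether forces the cis ring fusion and so places C11 on the β face, the methyl group should take the convex side away from C8, and the C8 radical is reduced by the stannane.

Step 11
Reactants: 17 cis-fused tricyclic ethyl acetal
Product: 18 C10 alcohol: 10α-hydroxy analogue of 17
Conditions: Bu4NF, THF, rt
Reagents that add atoms: none
Why: Fluoride cleavage of the only silyl ether in the molecule; the acetal and the alkene are inert to it.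

Step 12
Reactants: 18 C10 alcohol
Product: 19 C10 ketone: 10-oxo analogue of 17
Conditions: Dess–Martin periodinane, NaHCO3, CH2Cl2, 0 °C to rt
Reagents that add atoms: none
Why: Buffered hypervalent-iodine oxidation of a secondary alcohol; the neutral medium protects the now epimerisable, doubly activated C1–H, and the sacrificial stereocentre is erased here.

Step 13
Reactants: 19 C10 ketone
Product: 21 (9R)-α-hydroxy ketone: 9α-hydroxy-10-oxo acetal, via sodium enolate 20 (not isolated)
Conditions: NaN(SiMe3)2, THF, −78 °C; then 2-(phenylsulfonyl)-3-phenyloxaziridine, −78 °C; NH4Cl (aq.)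
Reagents that add atoms: 2-(phenylsulfonyl)-3-phenyloxaziridine, O=S(=O)(c1ccccc1)N1OC1c1ccccc1
Why: Kinetic deprotonation by the bulky amide at the accessible C9 methylene rather than at the tertiary ring-fusion C1, then electrophilic oxygen transfer from the N-sulfonyloxaziridine to the enolate; the β face is covered by the cis-fused acetal ring at C6 and C7, so oxygen should arrive on the α face.

Step 14
Reactants: 21 (9R)-α-hydroxy ketone
Product: 22 α-silyloxy ketone: 9α-(tert-butyldimethylsilyloxy)-10-oxo acetal
Conditions: tBuMe2SiOTf, 2,6-lutidine, CH2Cl2, −78 °C
Reagents that add atoms: tert-butyldimethylsilyl trifluoromethanesulfonate, CC(C)(C)[Si](C)(C)OS(=O)(=O)C(F)(F)F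
Why: Silylation of the secondary ketol with a weak, hindered base at low temperature, which blocks ketol rearrangement and does not enolise the ketone.

Step 15
Reactants: 22 α-silyloxy ketone
Product: 23 exocyclic alkene: 9α-(tert-butyldimethylsilyloxy)-10-methylidene acetal
Conditions: Cp2TiMe2, toluene, 65 °C, dark
Reagents that add atoms: dimethyltitanocene, [CH3-].[CH3-].[Ti+4].c1cc[cH-]c1.c1cc[cH-]c1
Why: Carbonyl methylenation by the titanium methylidene formed on heating Cp2TiMe2; the reagent is non-basic, so the hindered ketone is olefinated without epimerising C1, and the acetal is not attacked.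

Step 16
Reactants: 23 exocyclic alkene
Product: 25 diol: (6R)-6-hydroxy, C12 primary alcohol, 9α-(tert-butyldimethylsilyloxy), 10-methylidene (11S), via lactol 24 (not isolated)
Conditions: pyridinium p-toluenesulfonate, THF/H2O (4:1), 50 °C; then NaBH4, MeOH, 0 °C
Reagents that add atoms: water, O
Why: Mild acid hydrolysis of the 2-alkoxytetrahydrofuran acetal, which is far more labile than the secondary silyl ether, followed by borohydride reduction of the lactol through its open hydroxy aldehyde.

Step 17
Reactants: 25 diol
Product: 26 bis(triethylsilyl) ether of 25 (O6 and O12)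
Conditions: Et3SiOTf, 2,6-lutidine, CH2Cl2, −78 to 0 °C
Reagents that add atoms: triethylsilyl trifluoromethanesulfonate, CC[Si](CC)(CC)OS(=O)(=O)C(F)(F)F
Why: Exhaustive silylation with a reactive silyl triflate, needed for the hindered C6 hydroxyl; no selectivity is required.

Step 18
Reactants: 26 bis(triethylsilyl) ether
Product: 27 aldehyde: (11S)-C12 aldehyde with 6β-triethylsilyloxy, 9α-(tert-butyldimethylsilyloxy), 10-methylidene
Conditions: (COCl)2, DMSO, CH2Cl2, −78 to −30 °C; then Et3N, −78 to 0 °C
Reagents that add atoms: none
Why: Direct Swern oxidation of a primary triethylsilyl ether: the chlorosulfonium ion attacks the unhindered primary Si–O oxygen, Et3SiCl is lost and the alkoxysulfonium ion collapses to the aldehyde, while the secondary silyl ethers are too hindered to react at this temperature.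

Step 19
Reactants: 28 3-methylbut-3-en-2-one
Product: 29 2-methyl-3-(trimethylsilyloxy)buta-1,3-diene
Conditions: Me3SiOTf, Et3N, Et2O, 0 °C
Reagents that add atoms: trimethylsilyl trifluoromethanesulfonate, C[Si](C)(C)OS(=O)(=O)C(F)(F)F
Why: Soft enolisation and O-silylation; the methyl group is the only enolisable position, so a single silyl enol ether can form.

Step 20
Reactants: 27 aldehyde; 29 2-methyl-3-(trimethylsilyloxy)buta-1,3-diene
Product: 30 β-hydroxy enone: (12S)-12-hydroxy-14-oxo side chain (11,12-syn), silyl ethers as in 27
Conditions: BF3·OEt2, CH2Cl2, −78 °C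
Reagents that add atoms: none
Why: Mukaiyama aldol addition through an open transition state; by the Felkin–Anh model the enol silane attacks the aldehyde anti to the large C7 substituent on C11, which should give the 11,12-syn carbinol, and the non-basic conditions keep C11 from epimerising.

Step 21
Reactants: 30 β-hydroxy enone
Product: 31 β-acetoxy enone: (12S)-12-acetoxy-14-oxo side chain
Conditions: Ac2O, pyridine, 4-(dimethylamino)pyridine (cat.), CH2Cl2, 0 °C
Reagents that add atoms: acetic anhydride, CC(=O)OC(C)=O
Why: Acylation of the only free hydroxyl in the molecule, so the acetate is placed on O12 without any selectivity problem; weak base and low temperature restrain β-elimination.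

Step 22
Reactants: 31 β-acetoxy enone
Product: 32 (14R)-allylic alcohol: bis-silyl ether of the target (O6 triethylsilyl, O9 tert-butyldimethylsilyl)
Conditions: (S)-2-methyl-CBS-oxazaborolidine (20 mol %), catecholborane, toluene, −78 °C
Reagents that add atoms: none
Why: Corey–Bakshi–Shibata reduction: the ketone binds to the oxazaborolidine with the isopropenyl group as the large substituent and receives hydride on the face that gives the 14R carbinol, 1,3-syn to O12; catecholborane at low temperature leaves the alkenes and the acetate alone.

Step 23
Reactants: 32 (14R)-allylic alcohol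
Product: 33 CNP0151410.1, the (1R,4S,5R,6R,7S,9R,11S,12S,14R) 12-acetate (target numbering)
Conditions: HF·pyridine, pyridine, THF, 0 °C to rt
Reagents that add atoms: none
Why: Fluoride-mediated cleavage of both silyl ethers in a buffered, weakly acidic medium, which avoids the alkoxide that would trigger 1,3-migration of the acetate from O12 to O14.

## Compound list

1 | cyclohepta-1,3-diene | C1=CC=CCCC1 | starting material
2 | (1R,5S)-6,7-dioxabicyclo[3.2.2]non-8-ene | C1CC[C@H]2C=C[C@@H]1OO2 | intermediate
3 | (R)-4-hydroxycyclohept-2-en-1-one | O=C1CCC[C@@H](O)C=C1 | intermediate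
4 | (R)-4-(tert-butyldimethylsilyloxy)cyclohept-2-en-1-one | O=C1CCC[C@@H](O[Si](C)(C)C(C)(C)C)C=C1 | intermediate
5 | (E)-but-2-en-1-ol | C/C=C/CO | starting material
6 | methyl chloroformate | COC(=O)Cl | starting material
7 | (E)-but-2-enyl methyl carbonate | C/C=C/COC(=O)OC | intermediate
8 | vinylmagnesium bromide | C=C[Mg]Br | starting material
9 | bromomagnesium (3R,4R)-4-(tert-butyldimethylsilyloxy)-3-vinylcyclohept-1-en-1-olate (not isolated) | Br[Mg]OC1=C[C@@H](C=C)[C@H](O[Si](C)(C)C(C)(C)C)CCC1 | intermediate
10 | (2R,3R,4R)-2-[(2S)-but-3-en-2-yl]-4-(tert-butyldimethylsilyloxy)-3-vinylcycloheptan-1-one | O=C1CCC[C@@H](O[Si](C)(C)C(C)(C)C)[C@H](C=C)[C@H]1[C@@H](C)C=C | intermediate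
11 | 10α-(tert-butyldimethylsilyloxy)-4β-methyl-1αH,5βH-bicyclo[5.3.0]dec-2-en-6-one (target numbering; 1R,4S,5R,10R) | O=C1CCC[C@@H](O[Si](C)(C)C(C)(C)C)[C@@H]2C=C[C@H](C)[C@@H]12 | intermediate
12 | trimethylsilyl enol ether of 11 (C6=C7; not isolated) | C[Si](C)(C)OC1=CCC[C@@H](O[Si](C)(C)C(C)(C)C)[C@@H]2C=C[C@H](C)[C@@H]12 | intermediate
13 | 10α-(tert-butyldimethylsilyloxy)-4β-methyl-1αH,5βH-bicyclo[5.3.0]deca-2,7-dien-6-one (target numbering) | O=C1C=CC[C@@H](O[Si](C)(C)C(C)(C)C)[C@@H]2C=C[C@H](C)[C@@H]12 | intermediate
14 | (6R)-10α-(tert-butyldimethylsilyloxy)-4β-methyl-1αH,5βH-bicyclo[5.3.0]deca-2,7-dien-6β-ol (target numbering) | O[C@@H]1C=CC[C@@H](O[Si](C)(C)C(C)(C)C)[C@@H]2C=C[C@H](C)[C@@H]12 | intermediate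
15 | ethyl prop-1-enyl ether (E/Z mixture) | CCOC=CC | starting material
16 | 6β-(2-bromo-1-ethoxypropoxy) ether of 14 (mixture at the two chain carbons) | CCOC(C(C)Br)O[C@@H]1C=CC[C@@H](O[Si](C)(C)C(C)(C)C)[C@@H]2C=C[C@H](C)[C@@H]12 | intermediate
17 | cis-fused tricyclic ethyl acetal (O6–C12 bridge, C7–C11 β, 11S, 10α-silyloxy; C12 anomers) | CCOC1O[C@@H]2[C@H]([C@@H]1C)CC[C@@H](O[Si](C)(C)C(C)(C)C)[C@@H]3C=C[C@H](C)[C@H]32 | intermediate
18 | 10α-hydroxy tricyclic ethyl acetal | CCOC1O[C@@H]2[C@H]([C@@H]1C)CC[C@@H](O)[C@@H]3C=C[C@H](C)[C@H]32 | intermediate
19 | 10-oxo tricyclic ethyl acetal | CCOC1O[C@@H]2[C@H]([C@@H]1C)CCC(=O)[C@@H]3C=C[C@H](C)[C@H]32 | intermediate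
20 | sodium C9=C10 enolate of 19 (not isolated) | CCOC1O[C@@H]2[C@H]([C@@H]1C)CC=C(O[Na])[C@@H]3C=C[C@H](C)[C@H]32 | intermediate
21 | (9R)-9α-hydroxy-10-oxo tricyclic ethyl acetal | CCOC1O[C@@H]2[C@H]([C@@H]1C)C[C@@H](O)C(=O)[C@@H]3C=C[C@H](C)[C@H]32 | intermediate
22 | 9α-(tert-butyldimethylsilyloxy)-10-oxo tricyclic ethyl acetal | CCOC1O[C@@H]2[C@H]([C@@H]1C)C[C@@H](O[Si](C)(C)C(C)(C)C)C(=O)[C@@H]3C=C[C@H](C)[C@H]32 | intermediate
23 | 9α-(tert-butyldimethylsilyloxy)-10-methylidene tricyclic ethyl acetal | CCOC1O[C@@H]2[C@H]([C@@H]1C)C[C@@H](O[Si](C)(C)C(C)(C)C)C(=C)[C@@H]3C=C[C@H](C)[C@H]32 | intermediate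
24 | lactol of 23 (C12 hemiacetal; not isolated) | OC1O[C@@H]2[C@H]([C@@H]1C)C[C@@H](O[Si](C)(C)C(C)(C)C)C(=C)[C@@H]3C=C[C@H](C)[C@H]32 | intermediate
25 | diol: 6β-hydroxy, C12 primary alcohol, 9α-(tert-butyldimethylsilyloxy), 10-methylidene, 11S | OC[C@@H](C)[C@@H]1C[C@@H](O[Si](C)(C)C(C)(C)C)C(=C)[C@@H]2C=C[C@H](C)[C@H]2[C@@H]1O | intermediate
26 | O6,O12-bis(triethylsilyl) ether of 25 | CC[Si](CC)(CC)OC[C@@H](C)[C@@H]1C[C@@H](O[Si](C)(C)C(C)(C)C)C(=C)[C@@H]2C=C[C@H](C)[C@H]2[C@@H]1O[Si](CC)(CC)CC | intermediate
27 | (11S)-C12 aldehyde, 6β-triethylsilyloxy, 9α-(tert-butyldimethylsilyloxy), 10-methylidene | O=C[C@@H](C)[C@@H]1C[C@@H](O[Si](C)(C)C(C)(C)C)C(=C)[C@@H]2C=C[C@H](C)[C@H]2[C@@H]1O[Si](CC)(CC)CC | intermediate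
28 | 3-methylbut-3-en-2-one | CC(=O)C(C)=C | starting material
29 | 2-methyl-3-(trimethylsilyloxy)buta-1,3-diene | C=C(C)C(=C)O[Si](C)(C)C | intermediate
30 | (12S)-12-hydroxy-14-oxo compound (β-hydroxy enone), silyl ethers as in 27 | C=C(C)C(=O)C[C@H](O)[C@@H](C)[C@@H]1C[C@@H](O[Si](C)(C)C(C)(C)C)C(=C)[C@@H]2C=C[C@H](C)[C@H]2[C@@H]1O[Si](CC)(CC)CC | intermediate
31 | (12S)-12-acetoxy-14-oxo compound | C=C(C)C(=O)C[C@H](OC(C)=O)[C@@H](C)[C@@H]1C[C@@H](O[Si](C)(C)C(C)(C)C)C(=C)[C@@H]2C=C[C@H](C)[C@H]2[C@@H]1O[Si](CC)(CC)CC | intermediate
32 | (14R)-14-hydroxy-12-acetoxy compound, O6 triethylsilyl and O9 tert-butyldimethylsilyl ethers | C=C(C)[C@H](O)C[C@H](OC(C)=O)[C@@H](C)[C@@H]1C[C@@H](O[Si](C)(C)C(C)(C)C)C(=C)[C@@H]2C=C[C@H](C)[C@H]2[C@@H]1O[Si](CC)(CC)CC | intermediate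
33 | CNP0151410.1, (1R,4S,5R,6R,7S,9R,11S,12S,14R) 12-acetate (target numbering) | C=C(C)[C@H](O)C[C@H](OC(C)=O)[C@@H](C)[C@@H]1C[C@@H](O)C(=C)[C@@H]2C=C[C@H](C)[C@H]2[C@@H]1O | target

## Step count and least certain steps

Total step count: 23. Longest linear sequence: 21 steps (steps 1 to 3, 5 to 18 and 20 to 23); steps 4 and 19 are side branches.

**Step 5 (key step).** The magnesium enolate may be captured too slowly by the iridium allyl complex. Proton transfer would then scramble the enolate position, and the small methyl substituent of the crotyl unit may erode both the branched preference and the facial control at C4. Fallback from 4, returning at 10: run the copper-catalysed vinyl addition in the presence of Me3SiCl and isolate the trimethylsilyl enol ether F1. Then allylate F1 with 7 under [Ir(cod)Cl]2 and the same phosphoramidite with fluoride activation (CsF, ZnF2, 1,2-dimethoxyethane, 50 °C). This separates the two events and releases the enolate only in the presence of the allyl complex.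

**Step 8.** Hydride delivery to the wrong face of C6 is possible, because the conformational bias of a seven-membered enone is weaker than that of a cyclohexenone. Fallback from 13, returning at 14: accept the reduction to the 6α-alcohol F2 and invert it by Mitsunobu reaction (4-nitrobenzoic acid, PPh3, diisopropyl azodicarboxylate, THF) to the 6β 4-nitrobenzoate F3. Methanolysis (K2CO3, MeOH) then gives 14.

**Step 10.** Facial discrimination at the planar C11 radical may be low, so that the methyl group is partly placed on the concave side; transannular capture of the C8 radical is a lesser risk. Fallback from 17, returning at 17: hydrolyse the acetal (pyridinium p-toluenesulfonate, THF/H2O) to the lactol F4 and oxidise it (Ag2CO3 on Celite, toluene, reflux) to the γ-lactone F5. Equilibrate C11 with DBU to the convex-face methyl epimer, which is both the more stable one and the one required. Reduce back to F4 with iBu2AlH at −78 °C and re-form 17 with EtOH and pyridinium p-toluenesulfonate. Kinetic control is thereby replaced by thermodynamic control.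

**Step 13.** Deprotonation may occur at the doubly activated C1–H instead of C9, with epimerisation of the ring fusion or migration of the C2=C3 alkene; oxygen transfer may also be unselective between the faces. Fallback from 19, returning at 23: methylenate 19 first with Cp2TiMe2 to the exocyclic alkene F6. Carry out an allylic hydroxylation with SeO2 (cat.) and tBuOOH in CH2Cl2 (ene reaction, then [2,3] shift, preferring the ring methylene over the methine) to the allylic alcohol F7. Silylate with tBuMe2SiOTf and 2,6-lutidine to 23. No C10 enolate is formed on this path.

**Step 20.** Felkin–Anh discrimination may be insufficient, the triethylsilyl ether may suffer under the Lewis acid, or the β-hydroxy enone may close by oxa-Michael addition. Fallback from 27 and 28, returning at 30: enolise 28 with (+)-chlorodiisopinocampheylborane and Et3N in Et2O at −78 °C to the boron enolate F8, or with its enantiomer, whichever reinforces the Felkin–Anh sense. Add 27 and work up with H2O2 at pH 7. The closed, reagent-controlled transition state needs no Lewis acid.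

## Further compounds

F1 | step 5 | trimethylsilyl enol ether of trans-4-(tert-butyldimethylsilyloxy)-3-vinylcycloheptanone | C[Si](C)(C)OC1=C[C@@H](C=C)[C@H](O[Si](C)(C)C(C)(C)C)CCC1
F2 | step 8 | 6α-alcohol, the C6 epimer of 14 | O[C@H]1C=CC[C@@H](O[Si](C)(C)C(C)(C)C)[C@@H]2C=C[C@H](C)[C@@H]12
F3 | step 8 | 6β 4-nitrobenzoate of 14 | O=C(O[C@@H]1C=CC[C@@H](O[Si](C)(C)C(C)(C)C)[C@@H]2C=C[C@H](C)[C@@H]12)c1ccc([N+](=O)[O-])cc1
F4 | step 10 | lactol of 17 (C12 hemiacetal, 10α-silyloxy) | OC1O[C@@H]2[C@H]([C@@H]1C)CC[C@@H](O[Si](C)(C)C(C)(C)C)[C@@H]3C=C[C@H](C)[C@H]32
F5 | step 10 | cis-fused γ-lactone (C12 carbonyl, 11S methyl on the convex face, 10α-silyloxy) | O=C1O[C@@H]2[C@H]([C@@H]1C)CC[C@@H](O[Si](C)(C)C(C)(C)C)[C@@H]3C=C[C@H](C)[C@H]32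
F6 | step 13 | 10-methylidene tricyclic ethyl acetal without C9 oxygen | CCOC1O[C@@H]2[C@H]([C@@H]1C)CCC(=C)[C@@H]3C=C[C@H](C)[C@H]32
F7 | step 13 | 9α-hydroxy-10-methylidene tricyclic ethyl acetal | CCOC1O[C@@H]2[C@H]([C@@H]1C)C[C@@H](O)C(=C)[C@@H]3C=C[C@H](C)[C@H]32
F8 | step 20 | diisopinocampheylboron enolate of 28 | C=C(C)C(=C)OB([C@H]1C[C@H]2C[C@@H]([C@@H]1C)C2(C)C)[C@H]1C[C@H]2C[C@@H]([C@@H]1C)C2(C)C
A1 | alternative 1 | cis-fused bicyclic ethyl acetal with 9α-silyloxy and 10-methylidene (same compound as 23) | CCOC1O[C@@H]2[C@H]([C@@H]1C)C[C@@H](O[Si](C)(C)C(C)(C)C)C(=C)[C@@H]3C=C[C@H](C)[C@H]32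
A2 | alternative 1 | bromoacetal of the C6 allylic alcohol with C7=C8 alkene, 9α-silyloxy and 10-methylidene | CCOC(C(C)Br)O[C@@H]1C=C[C@@H](O[Si](C)(C)C(C)(C)C)C(=C)[C@@H]2C=C[C@H](C)[C@@H]12
A3 | alternative 2 | trans-fused hydroazulen-9-one with a C10 hydroxymethyl group | CC(C)(C)[Si](C)(C)OC[C@@H](C)[C@@H]1CC(=O)[C@H](CO)[C@@H]2C=C[C@H](C)[C@H]2[C@@H]1O[Si](C)(C)C(C)(C)C
A4 | alternative 2 | trans-hydrindane tertiary epoxy alcohol (C9 carbinol carrying the C10 oxirane) | CC(C)(C)[Si](C)(C)OC[C@@H](C)[C@@H]1C[C@](O)([C@H]3CO3)[C@@H]2C=C[C@H](C)[C@H]2[C@@H]1O[Si](C)(C)C(C)(C)C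
A5 | alternative 3 | trans-fused hydroazulen-9-one with the C10 exocyclic methylene | CC(C)(C)[Si](C)(C)OC[C@@H](C)[C@@H]1CC(=O)C(=C)[C@@H]2C=C[C@H](C)[C@H]2[C@@H]1O[Si](C)(C)C(C)(C)C
A6 | alternative 3 | cyclopentene carrying the C10 vinyl iodide on C1 and the C6 silyloxy / C7 methylidene chain on C5 | CC(C)(C)[Si](C)(C)OC[C@@H](C)C(=C)[C@@H](O[Si](C)(C)C(C)(C)C)[C@@H]1[C@@H](C)C=C[C@H]1C(I)=C
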